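**Retrosynthetic overview**

- Numbering: lactone O1, C2 (C=O), C3 (CH3), C4 (O-acyl), C5; chain C6–C18 (CH3 on C7, C11, C15; furan-3-yl on C18).
- Feature: the exocyclic E C5=C6 alkene (C7 trans to O1) sits beside the only stereocentre, C7 (S). Butenolide ring A, this geometry and C7 are all made by additions across a terminal C5≡C6 alkyne (O1–C5, then C6–C7).
- Disconnections, backwards: O4–palmitoyl; O4–CH3; C10–C11 (B-alkyl Suzuki of the C1–C10 alkene with the C11–C18 furyl dienyl iodide); C9=C10 (Wittig); O1–C5 and C6–C7 (palladium cascade of an enynoic acid with (E)-but-2-enal).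
- Fragments: the enynoic acid from a propanoate aldol with a silylated ynal, oxidation, E-selective O-methylation and fluoride unmasking; the iodide from 3-bromofuran by two Negishi couplings with one pent-3-ynylzinc reagent, each followed by alkyne hydrozirconation–iodination.
- Ring order: the furan (ring B) is bought; ring A is the only ring formed, in step 6.

Key step: step 6

Remark on the chemistry: the sense of asymmetric induction of the pyridine–oxazoline ligand in step 6 cannot be predicted with confidence; the (S)-ligand is written, and its enantiomer is to be used if it should lead to (R)-configured C7.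

**Route**

Step 1
Reactants: 1 propanoyl chloride; 2 2-(trimethylsilyl)ethanol
Product: 3 2-(trimethylsilyl)ethyl propanoate
Conditions: pyridine, CH2Cl2, 0 °C → rt
Reagents that add atoms: none
Why: Esterification of a primary alcohol with an acid chloride; this ester is chosen because fluoride can later free the acid without hydroxide.

Step 2
Reactants: 3 2-(trimethylsilyl)ethyl propanoate; 4 3-(trimethylsilyl)prop-2-ynal
Product: 6 2-(trimethylsilyl)ethyl 3-hydroxy-2-methyl-5-(trimethylsilyl)pent-4-ynoate (mixture of racemic diastereomers), via lithium ester enolate 5 (not isolated)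
Conditions: LiN(iPr)2, THF, −78 °C; then 4, −78 °C; aq. NH4Cl
Reagents that add atoms: none
Why: Aldol addition of a preformed lithium ester enolate to a non-enolisable ynal, which should add 1,2 at low temperature; both new stereocentres are erased in steps 3 and 4, so no control is needed.

Step 3
Reactants: 6 2-(trimethylsilyl)ethyl 3-hydroxy-2-methyl-5-(trimethylsilyl)pent-4-ynoate
Product: 7 2-(trimethylsilyl)ethyl 2-methyl-3-oxo-5-(trimethylsilyl)pent-4-ynoate (racemic)
Conditions: Dess–Martin periodinane, CH2Cl2, 0 °C → rt
Reagents that add atoms: none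
Why: Dess–Martin oxidation of the propargylic secondary alcohol should give the β-keto ester under near-neutral conditions that leave both silyl groups intact.

Step 4
Reactants: 7 2-(trimethylsilyl)ethyl 2-methyl-3-oxo-5-(trimethylsilyl)pent-4-ynoate
Product: 9 2-(trimethylsilyl)ethyl (2E)-3-methoxy-2-methyl-5-(trimethylsilyl)pent-2-en-4-ynoate, via potassium enolate 8 (not isolated)
Conditions: KN(SiMe3)2, 18-crown-6, THF, −78 °C; then MeOTf, −78 → −20 °C
Reagents that add atoms: methyl trifluoromethanesulfonate, COS(=O)(=O)C(F)(F)F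
Why: O-Alkylation of a β-keto ester enolate: the crown-complexed, ion-separated potassium enolate should adopt the extended form with O− anti to the ester carbonyl and be methylated on oxygen by the hard electrophile, giving the E enol ether (ester cis to the slim alkynyl group), while the α-methyl group disfavours C-alkylation.

Step 5
Reactants: 9 2-(trimethylsilyl)ethyl (2E)-3-methoxy-2-methyl-5-(trimethylsilyl)pent-2-en-4-ynoate
Product: 11 (2E)-3-methoxy-2-methylpent-2-en-4-ynoic acid, via tetrabutylammonium carboxylate 10 (not isolated)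
Conditions: Bu4NF (2.5 equiv), THF, 0 °C → rt; then 1 M HCl to pH 3, 0 °C
Reagents that add atoms: none
Why: Fluoride-induced protodesilylation of the alkynylsilane and β-elimination of the 2-(trimethylsilyl)ethyl ester unmask the terminal alkyne and the acid under non-hydrolytic conditions that should leave the enol ether and its geometry alone.

Step 6
Reactants: 11 (2E)-3-methoxy-2-methylpent-2-en-4-ynoic acid; 12 (E)-but-2-enal
Product: 13 (3S,4E)-4-(3-methoxy-4-methyl-5-oxofuran-2(5H)-ylidene)-3-methylbutanal
Conditions: Pd(OAc)2 (5 mol %), (S)-4-tert-butyl-2-(pyridin-2-yl)-4,5-dihydrooxazole (6 mol %), LiBr (10 mol %), 12 (5 equiv), MeCN/AcOH (10:1), 25 °C, dark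
Reagents that add atoms: none
Why: Proposed new method: the ligated divalent palladium π-activates the terminal alkyne of 11, and the carboxylate, held cis to the alkyne by the E enol ether, attacks C5 from the face opposite the metal in a 5-exo-dig closure (O1–C5) that forms butenolide ring A and puts palladium on C6 trans to O1. The C6–Pd bond then adds syn across the C=C bond of 12 with C6 going to the β-carbon (C6–C7, retention at C6), and the palladium enolate is protonated by the proton set free in the lactonisation, so divalent palladium is returned without a redox change while bromide and the chelating ligand hold back β-hydride elimination. The closest known reaction type is the Pd(OAc)2/LiBr-catalysed cyclisation of alkynoic acids with conjugate trapping of the alkenylpalladium by acrolein or vinyl ketones, together with pyridine–oxazoline-controlled conjugate additions of organopalladium species to β-substituted enones; a β-methyl enal in the cascade and its enantiocontrol are the untested parts. The new stereocentre C7 is set in the insertion, where the tert-butyl group of the ligand should differentiate the two faces of the coordinated enal. The E geometry of C5=C6 needs anti-oxypalladation followed by retentive insertion and is secured by the terminal alkyne, because the carbon substituent enters after ring closure at the position that palladium held; the same terminal alkyne directs palladium to the unhindered carbon and so favours 5-exo over 6-endo (pyranone) closure. Protonolysis of the C6–Pd bond before insertion is the main competitor and is countered by the excess of enal and the weakly acidic medium.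

Step 7
Reactants: 13 (3S,4E)-4-(3-methoxy-4-methyl-5-oxofuran-2(5H)-ylidene)-3-methylbutanal
Product: 14 (5E)-4-methoxy-3-methyl-5-[(2S)-2-methylpent-4-en-1-ylidene]furan-2(5H)-one
Conditions: Ph3PCH3Br, KN(SiMe3)2, THF, 0 °C; then 13, −78 → 0 °C
Reagents that add atoms: methyltriphenylphosphonium bromide, C[P+](c1ccccc1)(c1ccccc1)c1ccccc1.[Br-]
Why: Wittig methylenation: addition of Ph3P=CH2 to the aldehyde at −78 °C should outpace any deprotonation, so C7 (not α to the carbonyl) and the E C5=C6 alkene are kept.

Step 8
Reactants: 15 pent-3-yn-1-ol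
Product: 16 5-iodopent-2-yne
Conditions: PPh3, I2, imidazole, CH2Cl2, 0 °C → rt
Reagents that add atoms: iodine, II
Why: Appel-type iodination: the alcohol is activated as an alkoxyphosphonium ion and displaced by iodide (SN2) without touching the alkyne.

Step 9
Reactants: 16 5-iodopent-2-yne
Product: 17 pent-3-yn-1-ylzinc iodide (titrated THF solution containing LiCl, kept under Ar; one batch serves steps 10 and 12)
Conditions: Zn dust (activated by BrCH2CH2Br and Me3SiCl), LiCl, THF, 40 °C; decant, titrate with I2
Reagents that add atoms: zinc, [Zn]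
Why: Direct oxidative insertion of LiCl-activated zinc into a primary alkyl iodide gives a storable alkylzinc halide solution; the internal alkyne is inert to zinc and a homopropargylic zinc reagent has no easy cyclisation or elimination path.

Step 10
Reactants: 17 pent-3-yn-1-ylzinc iodide; 18 3-bromofuran
Product: 19 3-(pent-3-yn-1-yl)furan
Conditions: Pd(OAc)2 (2 mol %), SPhos (4 mol %), THF, 50 °C
Reagents that add atoms: none
Why: Negishi sp3–sp2 coupling of the alkylzinc reagent with the heteroaryl bromide; the alkylzinc tolerates the internal alkyne and the bulky biaryl phosphine favours reductive elimination over β-hydride elimination.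

Step 11
Reactants: 19 3-(pent-3-yn-1-yl)furan
Product: 21 3-[(3E)-4-iodopent-3-en-1-yl]furan, via alkenylzirconocene chloride 20 (not isolated)
Conditions: Cp2Zr(H)Cl (2 equiv), THF, rt → 50 °C, dark; then I2, THF, 0 °C
Reagents that add atoms: iodine, II
Why: Hydrozirconation–iodination: syn addition of Zr–H with excess Cp2Zr(H)Cl should equilibrate zirconium to the methyl-bearing carbon of the 2-alkyne, and iodinolysis with retention gives the E 2-iodoalkene (iodine trans to the chain).

Step 12
Reactants: 21 3-[(3E)-4-iodopent-3-en-1-yl]furan; 17 pent-3-yn-1-ylzinc iodide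
Product: 22 3-[(3E)-4-methylnon-3-en-7-yn-1-yl]furan
Conditions: Pd(dppf)Cl2 (3 mol %), THF, rt
Reagents that add atoms: none
Why: Negishi coupling of the alkenyl iodide with the alkylzinc reagent proceeds with retention of configuration and so fixes the E C15=C16 alkene.

Step 13
Reactants: 22 3-[(3E)-4-methylnon-3-en-7-yn-1-yl]furan
Product: 24 3-[(3E,7E)-8-iodo-4-methylnona-3,7-dien-1-yl]furan, via alkenylzirconocene chloride 23 (not isolated)
Conditions: Cp2Zr(H)Cl (2 equiv), THF, rt → 50 °C, dark; then I2, THF, 0 °C
Reagents that add atoms: iodine, II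
Why: Second hydrozirconation–iodination on the same regio- and stereochemical basis as step 11; the alkyne should react far faster than the trisubstituted alkene, and this sets the E geometry of the future C11=C12 alkene.

Step 14
Reactants: 14 (5E)-4-methoxy-3-methyl-5-[(2S)-2-methylpent-4-en-1-ylidene]furan-2(5H)-one; 24 3-[(3E,7E)-8-iodo-4-methylnona-3,7-dien-1-yl]furan
Product: 26 (5E)-5-[(2S,6E,10E)-13-(furan-3-yl)-2,6,10-trimethyltrideca-6,10-dien-1-ylidene]-4-methoxy-3-methylfuran-2(5H)-one, via B-alkyl-9-BBN 25 (not isolated)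
Conditions: 9-BBN (1.3 equiv), THF, 0 °C → rt; then 3 M aq. K3PO4, 24, Pd(dppf)Cl2 (5 mol %), AsPh3 (5 mol %), DMF, rt
Reagents that add atoms: none
Why: Hydroboration then B-alkyl Suzuki–Miyaura coupling: 9-BBN should add only to the monosubstituted C9=C10 alkene (boron on C10; the conjugated trisubstituted C5=C6 alkene and the lactone are inert), and the alkylborane couples with the alkenyl iodide with retention to form C10–C11.

Step 15
Reactants: 26 (5E)-5-[(2S,6E,10E)-13-(furan-3-yl)-2,6,10-trimethyltrideca-6,10-dien-1-ylidene]-4-methoxy-3-methylfuran-2(5H)-one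
Product: 28 (5E)-5-[(2S,6E,10E)-13-(furan-3-yl)-2,6,10-trimethyltrideca-6,10-dien-1-ylidene]-4-hydroxy-3-methylfuran-2(5H)-one, via lithium tetronate 27 (not isolated)
Conditions: LiCl (10 equiv), DMF, 80 °C, dark; then cold 0.5 M HCl
Reagents that add atoms: none
Why: Nucleophilic O-demethylation of a vinylogous methyl carbonate: chloride attacks the methyl group (SN2) and the stabilised tetronate leaves, a known reaction of 4-methoxybutenolides; acid and light are excluded so that the E C5=C6 alkene should survive.

Step 16
Reactants: 28 (5E)-5-[(2S,6E,10E)-13-(furan-3-yl)-2,6,10-trimethyltrideca-6,10-dien-1-ylidene]-4-hydroxy-3-methylfuran-2(5H)-one; 29 palmitoyl chloride (hexadecanoyl chloride)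
Product: 30 (2E)-2-[(2S,6E,10E)-13-(furan-3-yl)-2,6,10-trimethyltrideca-6,10-dien-1-ylidene]-4-methyl-5-oxo-2,5-dihydrofuran-3-yl hexadecanoate (CNP0269639.1)
Conditions: Et3N, CH2Cl2, −20 → 0 °C
Reagents that add atoms: none
Why: O-Acylation of the tetronic acid with the acid chloride and Et3N gives the C4 enol ester; C3 carries a methyl group, so C-acylation is not a competitor.

**Compound list**

1 | propanoyl chloride | CCC(=O)Cl | starting material
2 | 2-(trimethylsilyl)ethanol | C[Si](C)(C)CCO | starting material
3 | 2-(trimethylsilyl)ethyl propanoate | CCC(=O)OCC[Si](C)(C)C | intermediate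
4 | 3-(trimethylsilyl)prop-2-ynal | C[Si](C)(C)C#CC=O | starting material
5 | lithium 1-[2-(trimethylsilyl)ethoxy]prop-1-en-1-olate (enolate geometry not relevant) | CC=C([O-])OCC[Si](C)(C)C.[Li+] | intermediate
6 | 2-(trimethylsilyl)ethyl 3-hydroxy-2-methyl-5-(trimethylsilyl)pent-4-ynoate (diastereomer mixture, racemic) | CC(C(O)C#C[Si](C)(C)C)C(=O)OCC[Si](C)(C)C | intermediate
7 | 2-(trimethylsilyl)ethyl 2-methyl-3-oxo-5-(trimethylsilyl)pent-4-ynoate (racemic) | CC(C(=O)C#C[Si](C)(C)C)C(=O)OCC[Si](C)(C)C | intermediate
8 | potassium (3E)-4-{[2-(trimethylsilyl)ethoxy]carbonyl}-1-(trimethylsilyl)pent-3-en-1-yn-3-olate | C[Si](C)(C)CCOC(=O)/C(C)=C([O-])\C#C[Si](C)(C)C.[K+] | intermediate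
9 | 2-(trimethylsilyl)ethyl (2E)-3-methoxy-2-methyl-5-(trimethylsilyl)pent-2-en-4-ynoate | C[Si](C)(C)CCOC(=O)/C(C)=C(OC)\C#C[Si](C)(C)C | intermediate
10 | tetrabutylammonium (2E)-3-methoxy-2-methylpent-2-en-4-ynoate | C#C/C(OC)=C(C)\C(=O)[O-].CCCC[N+](CCCC)(CCCC)CCCC | intermediate
11 | (2E)-3-methoxy-2-methylpent-2-en-4-ynoic acid | C#C/C(OC)=C(C)\C(=O)O | intermediate
12 | (E)-but-2-enal | C/C=C/C=O | starting material
13 | (3S,4E)-4-(3-methoxy-4-methyl-5-oxofuran-2(5H)-ylidene)-3-methylbutanal | COC1=C(C)C(=O)O/C1=C/[C@@H](C)CC=O | intermediate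
14 | (5E)-4-methoxy-3-methyl-5-[(2S)-2-methylpent-4-en-1-ylidene]furan-2(5H)-one | COC1=C(C)C(=O)O/C1=C/[C@@H](C)CC=C | intermediate
15 | pent-3-yn-1-ol | CC#CCCO | starting material
16 | 5-iodopent-2-yne | CC#CCCI | intermediate
17 | pent-3-yn-1-ylzinc iodide | CC#CCC[Zn]I | intermediate
18 | 3-bromofuran | Brc1ccoc1 | starting material
19 | 3-(pent-3-yn-1-yl)furan | CC#CCCc1ccoc1 | intermediate
20 | chloridobis(cyclopentadienyl)[(2E)-5-(furan-3-yl)pent-2-en-2-yl]zirconium | C/C([Zr](Cl)(C1C=CC=C1)C1C=CC=C1)=C\CCc1ccoc1 | intermediate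
21 | 3-[(3E)-4-iodopent-3-en-1-yl]furan | C/C(I)=C\CCc1ccoc1 | intermediate
22 | 3-[(3E)-4-methylnon-3-en-7-yn-1-yl]furan | CC#CCC/C(C)=C/CCc1ccoc1 | intermediate
23 | chloridobis(cyclopentadienyl)[(2E,6E)-9-(furan-3-yl)-6-methylnona-2,6-dien-2-yl]zirconium | C/C([Zr](Cl)(C1C=CC=C1)C1C=CC=C1)=C\CC/C(C)=C/CCc1ccoc1 | intermediate
24 | 3-[(3E,7E)-8-iodo-4-methylnona-3,7-dien-1-yl]furan | C/C(I)=C\CC/C(C)=C/CCc1ccoc1 | intermediate
25 | (5E)-5-[(2S)-5-(9-borabicyclo[3.3.1]nonan-9-yl)-2-methylpentylidene]-4-methoxy-3-methylfuran-2(5H)-one | COC1=C(C)C(=O)O/C1=C/[C@@H](C)CCCB1C2CCCC1CCC2 | intermediate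
26 | (5E)-5-[(2S,6E,10E)-13-(furan-3-yl)-2,6,10-trimethyltrideca-6,10-dien-1-ylidene]-4-methoxy-3-methylfuran-2(5H)-one | COC1=C(C)C(=O)O/C1=C/[C@@H](C)CCC/C(C)=C/CC/C(C)=C/CCc1ccoc1 | intermediate
27 | lithium (2E)-2-[(2S,6E,10E)-13-(furan-3-yl)-2,6,10-trimethyltrideca-6,10-dien-1-ylidene]-4-methyl-5-oxo-2,5-dihydrofuran-3-olate | [Li+].[O-]C1=C(C)C(=O)O/C1=C/[C@@H](C)CCC/C(C)=C/CC/C(C)=C/CCc1ccoc1 | intermediate
28 | (5E)-5-[(2S,6E,10E)-13-(furan-3-yl)-2,6,10-trimethyltrideca-6,10-dien-1-ylidene]-4-hydroxy-3-methylfuran-2(5H)-one | OC1=C(C)C(=O)O/C1=C/[C@@H](C)CCC/C(C)=C/CC/C(C)=C/CCc1ccoc1 | intermediate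
29 | palmitoyl chloride (hexadecanoyl chloride) | CCCCCCCCCCCCCCCC(=O)Cl | starting material
30 | (2E)-2-[(2S,6E,10E)-13-(furan-3-yl)-2,6,10-trimethyltrideca-6,10-dien-1-ylidene]-4-methyl-5-oxo-2,5-dihydrofuran-3-yl hexadecanoate | CCCCCCCCCCCCCCCC(=O)OC1=C(C)C(=O)O/C1=C/[C@@H](C)CCC/C(C)=C/CC/C(C)=C/CCc1ccoc1 | target

**Count**

Total steps: 16. Longest linear sequence: 10 steps (steps 1–7 and 14–16, from propanoyl chloride). The iodide branch is 6 steps (8–13) before the coupling; the zinc reagent of step 9 is used in both step 10 and step 12.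

**Steps most likely to fail**

1. Step 6 (proposed new method). The C6–Pd bond may be protonated before the β-substituted enal inserts, closure may go 6-endo, or the ligand may discriminate the enal faces poorly. The fallback uses known chemistry, sets out from 11 and comes back at 13. Acid 11 would be iodolactonised with I2 and NaHCO3 in MeCN at 0 °C, an anti, 5-exo-dig addition that should give (5E)-5-(iodomethylidene)-4-methoxy-3-methylfuran-2(5H)-one F1 with iodine trans to O1. F1 would then serve as the alkenyl partner in an enantioselective redox-relay Heck reaction with (E)-but-2-en-1-ol (Pd2(dba)3 as the zerovalent palladium source, a chiral pyridine–oxazoline ligand, AgOTf to ionise the iodide, DMA, rt), a reaction type established for alkenyl electrophiles and acyclic alkenols. Oxidative addition with retention gives the alkenylpalladium, insertion places C6 on C3 of the alkenol (the future C7), and migration of palladium to the carbinol carbon releases aldehyde 13 with the E geometry intact. The ligand antipode chosen sets C7.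

2. Step 4. Methylation may go to carbon, or oxygen may be alkylated through the chelated enolate geometry, giving the Z enol ether whose acid cannot lactonise. The fallback sets out from 7 and comes back at 9. Keto ester 7 would be ketalised with HC(OMe)3 and catalytic TsOH to 2-(trimethylsilyl)ethyl 3,3-dimethoxy-2-methyl-5-(trimethylsilyl)pent-4-ynoate F2. F2 would then be heated with catalytic TsOH in toluene while methanol is distilled off. Elimination under these equilibrating conditions should favour the E enol ether 9 (methoxy anti to the ester carbonyl), since the Z isomer can return through the ketal.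

3. Step 15. The E C5=C6 alkene may isomerise, or dealkylation may stall, under hot halide conditions one step from the end. The fallback replaces the methyl ether by an acetal-type group that is removed cold; it sets out from 7 and comes back at 28. Enolate 8, made from 7 as in step 4, would be O-alkylated with chloromethyl methyl ether instead of MeOTf to give 2-(trimethylsilyl)ethyl (2E)-3-(methoxymethoxy)-2-methyl-5-(trimethylsilyl)pent-2-en-4-ynoate F3. Bu4NF would then give tetrabutylammonium (2E)-3-(methoxymethoxy)-2-methylpent-2-en-4-ynoate F4, and acidification would give (2E)-3-(methoxymethoxy)-2-methylpent-2-en-4-ynoic acid F5. The cascade of step 6 would give (3S,4E)-4-[3-(methoxymethoxy)-4-methyl-5-oxofuran-2(5H)-ylidene]-3-methylbutanal F6, and Wittig methylenation would give (5E)-4-(methoxymethoxy)-3-methyl-5-[(2S)-2-methylpent-4-en-1-ylidene]furan-2(5H)-one F7. Hydroboration with 9-BBN would give (5E)-5-[(2S)-5-(9-borabicyclo[3.3.1]nonan-9-yl)-2-methylpentylidene]-4-(methoxymethoxy)-3-methylfuran-2(5H)-one F8, and Suzuki coupling with 24 would give (5E)-5-[(2S,6E,10E)-13-(furan-3-yl)-2,6,10-trimethyltrideca-6,10-dien-1-ylidene]-4-(methoxymethoxy)-3-methylfuran-2(5H)-one F9. MgBr2·OEt2 in CH2Cl2 at 0 °C with aqueous work-up would then cleave the acetal and give 28 without heat.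

**Further compounds**

F1 | step 6 | (5E)-5-(iodomethylidene)-4-methoxy-3-methylfuran-2(5H)-one | COC1=C(C)C(=O)O/C1=C/I
F2 | step 4 | 2-(trimethylsilyl)ethyl 3,3-dimethoxy-2-methyl-5-(trimethylsilyl)pent-4-ynoate | COC(OC)(C#C[Si](C)(C)C)C(C)C(=O)OCC[Si](C)(C)C
F3 | step 15 | 2-(trimethylsilyl)ethyl (2E)-3-(methoxymethoxy)-2-methyl-5-(trimethylsilyl)pent-2-en-4-ynoate | C[Si](C)(C)CCOC(=O)/C(C)=C(OCOC)\C#C[Si](C)(C)C
F4 | step 15 | tetrabutylammonium (2E)-3-(methoxymethoxy)-2-methylpent-2-en-4-ynoate | C#C/C(OCOC)=C(C)\C(=O)[O-].CCCC[N+](CCCC)(CCCC)CCCC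
F5 | step 15 | (2E)-3-(methoxymethoxy)-2-methylpent-2-en-4-ynoic acid | C#C/C(OCOC)=C(C)\C(=O)O
F6 | step 15 | (3S,4E)-4-[3-(methoxymethoxy)-4-methyl-5-oxofuran-2(5H)-ylidene]-3-methylbutanal | COCOC1=C(C)C(=O)O/C1=C/[C@@H](C)CC=O
F7 | step 15 | (5E)-4-(methoxymethoxy)-3-methyl-5-[(2S)-2-methylpent-4-en-1-ylidene]furan-2(5H)-one | COCOC1=C(C)C(=O)O/C1=C/[C@@H](C)CC=C
F8 | step 15 | (5E)-5-[(2S)-5-(9-borabicyclo[3.3.1]nonan-9-yl)-2-methylpentylidene]-4-(methoxymethoxy)-3-methylfuran-2(5H)-one | COCOC1=C(C)C(=O)O/C1=C/[C@@H](C)CCCB1C2CCCC1CCC2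
F9 | step 15 | (5E)-5-[(2S,6E,10E)-13-(furan-3-yl)-2,6,10-trimethyltrideca-6,10-dien-1-ylidene]-4-(methoxymethoxy)-3-methylfuran-2(5H)-one | COCOC1=C(C)C(=O)O/C1=C/[C@@H](C)CCC/C(C)=C/CC/C(C)=C/CCc1ccoc1
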